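**Retrosynthetic overview**

1. Target 13 is a cyclohexane β-triketone; ring numbering used below: C1 ketone, C2 bearing the isobutyryl group, C3 enol carbon, C4 tertiary carbinol stereocentre with one prenyl group, C5 ketone, C6 gem-diprenyl carbon.
2. Key disconnection: the C1–C2 and C3–C4 ring bonds are made together, which turns 13 into its achiral isomer 11, the β-ketoacyl enol ester of 3,3,5-triprenylfuran-2,4-dione 6. A chiral isothiourea moves the acyl group from oxygen to C4 (C3–C4 bond, stereocentre), and the new diketone carbon then attacks the lactone carbonyl (C1–C2 bond).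
3. Enabling feature: in 13 the C4 hydroxyl and the C1 carbonyl are bridged by the C5(=O)–C6(prenyl)2 unit, so O–C1 can be closed as a five-membered furan-2,4-dione (tetronic acid) ring (furanone C2, C3, C4, C5 = target C1, C6, C5, C4). The lactone activates C1, carries the C4 oxygen at its final oxidation level, and, because C6 is quaternary, leaves C4 as the only enolisable carbon.
4. 11 comes from 6 and isobutyrylketene (from acyl Meldrum's acid 9); 6 comes from tetronic acid by palladium-catalysed double prenylation at furanone C3 and enolate prenylation at furanone C5. Racemic 6 is acceptable because its stereocentre is planarised in 11 and rebuilt under catalyst control.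
5. Ring order: the purchased furanone is the only ring up to 11; the carbocycle closes in the key step as the furanone opens.

Key step: step 5

Assumption: the HyperBTM enantiomer that delivers the (4R) carbinol is chosen by trial. Compound 13 is written in the enol tautomer of the target structure.

**Route**

Step 1
Reactants: 1 tetronic acid (4-hydroxyfuran-2(5H)-one); 2 prenyl acetate (3-methylbut-2-en-1-yl acetate, 2.3 equiv)
Product: 4 3,3-bis(3-methylbut-2-en-1-yl)furan-2,4(3H,5H)-dione, via 3-prenyltetronic acid 3 (not isolated)
Conditions: Pd(PPh3)4 (5 mol %), Et3N, THF, 55 °C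
Reagents that add atoms: prenyl acetate 2, CC(=O)OCC=C(C)C
Why: Tsuji–Trost allylation, in which the soft tetronate carbon attacks the π-(1,1-dimethylallyl)palladium intermediate at its unsubstituted terminus, O-allylated material re-ionises under zerovalent palladium, and the second alkylation makes C3 quaternary; no stereocentre is formed.

Step 2
Reactants: 4 3,3-bis(3-methylbut-2-en-1-yl)furan-2,4(3H,5H)-dione; 5 prenyl bromide (1-bromo-3-methylbut-2-ene)
Product: 6 (±)-3,3,5-tris(3-methylbut-2-en-1-yl)furan-2,4(3H,5H)-dione
Conditions: LiN(SiMe3)2 (1.05 equiv), THF, −78 °C; then 5, DMPU, −78 to −30 °C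
Reagents that add atoms: prenyl bromide 5, CC(C)=CCBr
Why: SN2 alkylation of a lithium ketone enolate by an allylic bromide at furanone C5, the only enolisable carbon of 4 because C3 is quaternary; the new stereocentre is formed as a racemate, which is harmless because it is planarised again in step 4.

Step 3
Reactants: 7 Meldrum's acid (2,2-dimethyl-1,3-dioxane-4,6-dione); 8 isobutyryl chloride (2-methylpropanoyl chloride)
Product: 9 5-(1-hydroxy-2-methylpropylidene)-2,2-dimethyl-1,3-dioxane-4,6-dione (isobutyryl Meldrum's acid)
Conditions: pyridine, CH2Cl2, 0 °C to rt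
Reagents that add atoms: isobutyryl chloride 8, CC(C)C(Cl)=O
Why: C-acylation of the strongly acidic Meldrum's acid by an acid chloride with pyridine (standard acyl Meldrum's acid synthesis), giving the enolised acyl derivative; no stereocentre.

Step 4
Reactants: 6 (±)-3,3,5-tris(3-methylbut-2-en-1-yl)furan-2,4(3H,5H)-dione; 9 isobutyryl Meldrum's acid (1.5 equiv, added slowly)
Product: 11 2-oxo-3,3,5-tris(3-methylbut-2-en-1-yl)-2,3-dihydrofuran-4-yl 4-methyl-3-oxopentanoate, via isobutyrylketene 10 (not isolated)
Conditions: toluene, 85 °C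
Reagents that add atoms: isobutyryl Meldrum's acid 9, CC(C)C(O)=C1C(=O)OC(C)(C)OC1=O
Why: Thermolysis of the acyl Meldrum's acid (retro-[4+2] loss of acetone and CO2) gives acylketene 10, which should be captured at oxygen by the enol tautomer of 6 (enolisation assisted by the acidic 9), the standard acylketene route to β-keto esters; furanone C5 becomes sp2, so racemic 6 converges on achiral 11.

Step 5
Reactants: 11 2-oxo-3,3,5-tris(3-methylbut-2-en-1-yl)-2,3-dihydrofuran-4-yl 4-methyl-3-oxopentanoate
Product: 13 (4R)-3,4-dihydroxy-2-(2-methylpropanoyl)-4,6,6-tris(3-methylbut-2-en-1-yl)cyclohex-2-ene-1,5-dione, via C-acylated lactone 12 (not isolated)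
Conditions: HyperBTM [cis-3-isopropyl-2-phenyl-3,4-dihydro-2H-benzo[4,5]thiazolo[3,2-a]pyrimidine] (10 mol %, whichever enantiomer leads to (4R)-13), CH2Cl2, 0 °C; then DBU (1.5 equiv), 0 °C to rt; aq. citric acid
Reagents that add atoms: none
Why: Proposed new method: the isothiourea attacks the enol-ester carbonyl of 11 and the resulting N-(β-ketoacyl)isothiouronium/furanone-enolate ion pair collapses at carbon (O-to-C acyl transfer), which forms the C3–C4 bond (target numbering) and gives lactone 12. DBU then enolises the new 1,3-diketone, whose central carbon attacks the lactone carbonyl and expels the tertiary alkoxide on C4, which forms the C1–C2 bond, frees the C4 hydroxyl and ends in the strongly acidic triketone enolate as thermodynamic sink. Closest known reaction types are the Lewis-base-catalysed enantioselective Steglich and Black O-to-C acyl or carboxyl transfers of five-membered heterocyclic enol esters and carbonates, DMAP-catalysed acetoacetyl transfer, and the base-mediated rearrangement of lactones carrying a pendant carbon acid into cyclic 1,3-diones (phthalide to indane-1,3-dione type); the β-ketoacyl migrating group, this enolate class and the coupling of both events are new. The carbocycle closes by a 6-(enolexo)-exo-trig Claisen attack across the five-membered lactone through a 7-oxabicyclo[2.2.1]heptane tetrahedral intermediate, whose collapse opens the temporary furanone ring. C4, the only stereocentre, is set in the C-acylation, where the catalyst-bound acyl group (conformation fixed by the S···O contact, one face blocked by the phenyl group) differentiates the enantiotopic faces of the planar enolate; the Claisen step does not touch C4. The step needs C- over O-acylation, a single enolate terminus and a single acyl acceptor: O-acylation only regenerates 11 while C-acylation is drained by the Claisen step, the quaternary gem-diprenyl carbon leaves C4 as the only nucleophilic carbon, and the diketone carbon can reach only the lactone carbonyl because attack on the ring ketone would give a cyclobutanol.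

**Compound list**

1 | tetronic acid (4-hydroxyfuran-2(5H)-one) | OC1=CC(=O)OC1 | starting material
2 | prenyl acetate (3-methylbut-2-en-1-yl acetate) | CC(=O)OCC=C(C)C | starting material
3 | 4-hydroxy-3-(3-methylbut-2-en-1-yl)furan-2(5H)-one (3-prenyltetronic acid) | CC(C)=CCC1=C(O)COC1=O | intermediate
4 | 3,3-bis(3-methylbut-2-en-1-yl)furan-2,4(3H,5H)-dione | CC(C)=CCC1(CC=C(C)C)C(=O)COC1=O | intermediate
5 | prenyl bromide (1-bromo-3-methylbut-2-ene) | CC(C)=CCBr | starting material
6 | (±)-3,3,5-tris(3-methylbut-2-en-1-yl)furan-2,4(3H,5H)-dione | CC(C)=CCC1OC(=O)C(CC=C(C)C)(CC=C(C)C)C1=O | intermediate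
7 | Meldrum's acid (2,2-dimethyl-1,3-dioxane-4,6-dione) | CC1(C)OC(=O)CC(=O)O1 | starting material
8 | isobutyryl chloride (2-methylpropanoyl chloride) | CC(C)C(Cl)=O | starting material
9 | 5-(1-hydroxy-2-methylpropylidene)-2,2-dimethyl-1,3-dioxane-4,6-dione | CC(C)C(O)=C1C(=O)OC(C)(C)OC1=O | intermediate
10 | isobutyrylketene (4-methylpent-1-ene-1,3-dione) | CC(C)C(=O)C=C=O | intermediate
11 | 2-oxo-3,3,5-tris(3-methylbut-2-en-1-yl)-2,3-dihydrofuran-4-yl 4-methyl-3-oxopentanoate (achiral enol ester) | CC(C)C(=O)CC(=O)OC1=C(CC=C(C)C)OC(=O)C1(CC=C(C)C)CC=C(C)C | intermediate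
12 | (5R)-5-(4-methyl-3-oxopentanoyl)-3,3,5-tris(3-methylbut-2-en-1-yl)furan-2,4(3H,5H)-dione | CC(C)C(=O)CC(=O)[C@@]1(CC=C(C)C)OC(=O)C(CC=C(C)C)(CC=C(C)C)C1=O | intermediate
13 | (4R)-3,4-dihydroxy-2-(2-methylpropanoyl)-4,6,6-tris(3-methylbut-2-en-1-yl)cyclohex-2-ene-1,5-dione | CC(C)=CCC1(CC=C(C)C)C(=O)C(C(=O)C(C)C)=C(O)[C@](O)(CC=C(C)C)C1=O | target

**Step count and risks**

Total steps: 5. Longest linear sequence: 4 (steps 1, 2, 4, 5; step 3 is a one-step branch).

Steps most likely to fail:

1. Step 5 (Proposed new method). The ion pair may not discriminate the enolate faces well enough. Free acylketene released from 11 may cause a racemic background C-acylation. The transannular Claisen attack may be slow, leaving room for retro-Claisen loss of the acyl group or base-induced acyloin ring contraction of 13. The fallback uses known chemistry, sets out from 8 and 5 and returns at 13. Friedel–Crafts acylation of commercial phloroglucinol with 8 (AlCl3, nitrobenzene) would give 2-methyl-1-(2,4,6-trihydroxyphenyl)propan-1-one F1. Exhaustive C-prenylation with 5 (NaOMe, MeOH, 0 °C) would pass through 2-methyl-1-[2,4,6-trihydroxy-3-(3-methylbut-2-en-1-yl)phenyl]propan-1-one F2 and deoxycohumulone F3 (neither isolated) and end, by dearomatising alkylation, in colupulone F4. The sodium enolate of F4 (NaN(SiMe3)2, THF, −78 °C) would then be hydroxylated at the monoprenylated ring carbon by an enantiopure (camphorsulfonyl)oxaziridine (electrophilic enolate hydroxylation), the antipode of the reagent being chosen for the (4R) sense, to give 13.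

2. Step 4. Capture of the ketene by the weakly enolised ketone may be slow, so that ketene dimerisation and thermal drift of the acyl group from oxygen to carbon (racemic 12) compete. The fallback sets out from 6 and returns at 11, replacing neutral enol capture by acylation of a preformed enolate with a masked acid chloride. Commercial methyl 4-methyl-3-oxopentanoate would be ketalised (ethylene glycol, TsOH, toluene, water removal) to methyl 2-[2-(propan-2-yl)-1,3-dioxolan-2-yl]acetate F5 and saponified (LiOH, THF–H2O) to 2-[2-(propan-2-yl)-1,3-dioxolan-2-yl]acetic acid F6. Treatment with 1-chloro-N,N,2-trimethylprop-1-en-1-amine under neutral conditions would give 2-[2-(propan-2-yl)-1,3-dioxolan-2-yl]acetyl chloride F7. The potassium enolate of 6 (KN(SiMe3)2, THF, −78 °C) would be O-acylated by F7 to 2-oxo-3,3,5-tris(3-methylbut-2-en-1-yl)-2,3-dihydrofuran-4-yl 2-[2-(propan-2-yl)-1,3-dioxolan-2-yl]acetate F8, and mild ketal hydrolysis (PPTS, acetone–H2O) would unmask the ketone to give 11.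

3. Step 2. O-alkylation, proton exchange leading to double alkylation at furanone C5, and Claisen self-condensation of the enolate with the lactone carbonyl may compete. The fallback sets out from 1 and returns at 6, installing the C5 prenyl group before C3 is made quaternary. Condensation of 1 with pyrrolidine (toluene, water removal) would give the vinylogous carbamate 4-(pyrrolidin-1-yl)furan-2(5H)-one F9. Lithiation at C5 (t-BuLi, THF, −78 °C) and alkylation with 5 would give 5-(3-methylbut-2-en-1-yl)-4-(pyrrolidin-1-yl)furan-2(5H)-one F10, and hydrolysis (dilute aq. HCl, THF, rt) would give 4-hydroxy-5-(3-methylbut-2-en-1-yl)furan-2(5H)-one F11. Double Tsuji–Trost prenylation at C3 with 2 (Pd(PPh3)4, Et3N, THF), passing through 4-hydroxy-3,5-bis(3-methylbut-2-en-1-yl)furan-2(5H)-one F12 (not isolated), would give 6.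

**Further compounds**

F1 | step 5 | 2-methyl-1-(2,4,6-trihydroxyphenyl)propan-1-one | CC(C)C(=O)c1c(O)cc(O)cc1O
F2 | step 5 | 2-methyl-1-[2,4,6-trihydroxy-3-(3-methylbut-2-en-1-yl)phenyl]propan-1-one | CC(C)C(=O)c1c(O)cc(O)c(CC=C(C)C)c1O
F3 | step 5 | deoxycohumulone, 2-methyl-1-[2,4,6-trihydroxy-3,5-bis(3-methylbut-2-en-1-yl)phenyl]propan-1-one | CC(C)C(=O)c1c(O)c(CC=C(C)C)c(O)c(CC=C(C)C)c1O
F4 | step 5 | colupulone, 3,5-dihydroxy-2-(2-methylpropanoyl)-4,6,6-tris(3-methylbut-2-en-1-yl)cyclohexa-2,4-dien-1-one | CC(C)C(=O)C1=C(O)C(CC=C(C)C)=C(O)C(CC=C(C)C)(CC=C(C)C)C1=O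
F5 | step 4 | methyl 2-[2-(propan-2-yl)-1,3-dioxolan-2-yl]acetate | COC(=O)CC1(C(C)C)OCCO1
F6 | step 4 | 2-[2-(propan-2-yl)-1,3-dioxolan-2-yl]acetic acid | OC(=O)CC1(C(C)C)OCCO1
F7 | step 4 | 2-[2-(propan-2-yl)-1,3-dioxolan-2-yl]acetyl chloride | ClC(=O)CC1(C(C)C)OCCO1
F8 | step 4 | 2-oxo-3,3,5-tris(3-methylbut-2-en-1-yl)-2,3-dihydrofuran-4-yl 2-[2-(propan-2-yl)-1,3-dioxolan-2-yl]acetate | CC(C)C1(CC(=O)OC2=C(CC=C(C)C)OC(=O)C2(CC=C(C)C)CC=C(C)C)OCCO1
F9 | step 2 | 4-(pyrrolidin-1-yl)furan-2(5H)-one | O=C1C=C(N2CCCC2)CO1
F10 | step 2 | 5-(3-methylbut-2-en-1-yl)-4-(pyrrolidin-1-yl)furan-2(5H)-one | CC(C)=CCC1OC(=O)C=C1N1CCCC1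
F11 | step 2 | 4-hydroxy-5-(3-methylbut-2-en-1-yl)furan-2(5H)-one | CC(C)=CCC1OC(=O)C=C1O
F12 | step 2 | 4-hydroxy-3,5-bis(3-methylbut-2-en-1-yl)furan-2(5H)-one | CC(C)=CCC1OC(=O)C(CC=C(C)C)=C1O
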